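**Retrosynthetic overview**
1. Target ⇐ hydrogenolysis of its tetra-O-benzyl ether.
2. Tetrabenzyl dimer ⇐ one-flask triple Friedel–Crafts cascade of two acyclic phloroglucinol aryl ethers. C4'–C4a' closes first (epoxide–arene, ring C of the lower unit), then C4–C4a (aldehyde–arene, ring C of the upper unit), then C4–C8' (cation capture, sets C4).
3. Upper partner (β-aryloxy α-silyloxy aldehyde) ⇐ lower partner (threo aryl epoxy ether) by epoxide hydrolysis, bis-silylation and selective Swern oxidation.
4. Threo aryl epoxy ether (O1–C2 bond) ⇐ Mitsunobu inversion of an erythro epoxy alcohol by 3,5-bis(benzyloxy)phenol; the epoxy alcohol ⇐ Sharpless kinetic resolution of racemic 1-phenylprop-2-en-1-ol. This single resolution fixes C2 and C3 of both units; rings A and B are bought.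

Assumption: racemic 1-phenylprop-2-en-1-ol and 3,5-bis(benzyloxy)phenol are bought; flavan numbering is used, with primed locants for the lower (C8-linked) unit.

**Route**

Step 1
Reactants: 1 (±)-1-phenylprop-2-en-1-ol
Product: 2 (1S,2R)-2,3-epoxy-1-phenylpropan-1-ol (erythro)
Conditions: Ti(OiPr)4 (10 mol %), L-(+)-DIPT (15 mol %), t-BuOOH (0.45 equiv), 4 Å MS, CH2Cl2, −20 °C
Reagents that add atoms: tert-butyl hydroperoxide (CC(C)(C)OO)
Why: Sharpless asymmetric epoxidation run as a kinetic resolution: with L-(+)-DIPT the (R)-alcohol is epoxidised much faster than the (S)-alcohol (left behind and removed by chromatography) and gives the erythro epoxy alcohol, which sets C1 (S) and C2 (R), the future C2 and C3 of both flavan units.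

Step 2
Reactants: 2 (1S,2R)-2,3-epoxy-1-phenylpropan-1-ol; 3 3,5-bis(benzyloxy)phenol
Product: 4 (2R)-2-[(R)-[3,5-bis(benzyloxy)phenoxy](phenyl)methyl]oxirane (threo)
Conditions: PPh3, DIAD, THF, 0 °C → rt
Reagents that add atoms: none
Why: Mitsunobu etherification, an SN2 displacement with inversion at the benzylic carbinol (the electron-withdrawing α-epoxide disfavours ionisation), turns the erythro alcohol into the threo aryl ether, which is the 2,3-cis relationship of the flavan.

Step 3
Reactants: 4 (2R)-2-[(R)-[3,5-bis(benzyloxy)phenoxy](phenyl)methyl]oxirane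
Product: 5 (2R,3R)-3-[3,5-bis(benzyloxy)phenoxy]-3-phenylpropane-1,2-diol
Conditions: KOH, DMSO/H2O (4:1), 80 °C
Reagents that add atoms: water (O)
Why: Base-mediated epoxide hydrolysis; hydroxide opens the terminal epoxide at the unhindered CH2 (SN2), so neither stereocentre is touched and no acid is present to trigger arene cyclisation.

Step 4
Reactants: 5 (2R,3R)-3-[3,5-bis(benzyloxy)phenoxy]-3-phenylpropane-1,2-diol
Product: 6 (2R,3R)-3-[3,5-bis(benzyloxy)phenoxy]-3-phenyl-1,2-bis(triethylsilyloxy)propane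
Conditions: Et3SiCl (2.5 equiv), imidazole, DMF, 0 °C → rt
Reagents that add atoms: chlorotriethylsilane (CC[Si](Cl)(CC)CC)
Why: Routine silylation of both hydroxyls, which prepares the primary position for direct oxidation and masks the future 3-OH of the upper unit.

Step 5
Reactants: 6 (2R,3R)-3-[3,5-bis(benzyloxy)phenoxy]-3-phenyl-1,2-bis(triethylsilyloxy)propane
Product: 7 (2S,3R)-3-[3,5-bis(benzyloxy)phenoxy]-3-phenyl-2-(triethylsilyloxy)propanal
Conditions: (COCl)2, DMSO, CH2Cl2, −78 → −35 °C; then Et3N, −78 → 0 °C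
Reagents that add atoms: none
Why: Swern oxidation in which the chlorosulfonium reagent cleaves and oxidises the primary triethylsilyl ether directly while the secondary silyl ether survives; the cold amine stage limits β-elimination of the aryloxide and epimerisation at C2.

Step 6
Reactants: 7 (2S,3R)-3-[3,5-bis(benzyloxy)phenoxy]-3-phenyl-2-(triethylsilyloxy)propanal; 4 (2R)-2-[(R)-[3,5-bis(benzyloxy)phenoxy](phenyl)methyl]oxirane (2.5 equiv)
Product: 11 (2R,3R,4R)-5,7-bis(benzyloxy)-4-[(2R,3R)-5,7-bis(benzyloxy)-3-hydroxy-2-phenylchroman-8-yl]-2-phenylchroman-3-ol, via lower-unit flavan-3-ol 8 (not isolated), via upper-unit silyloxy flavan-4-ol 9 (not isolated), via 3-O-silyl dimer 10 (not isolated)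
Conditions: 4, BF3·OEt2 (0.3 equiv), 4 Å MS, CH2Cl2, −78 °C, 20 min; then 7 added over 1 h, −78 → −30 °C; then Bu4NF, THF, 0 °C
Reagents that add atoms: none
Why: Proposed new method: BF3 first drives the 6-endo epoxide–arene closure of 4 at its unsubstituted epoxide carbon (ring C of the lower unit, 8, C2 and C3 untouched); aldehyde 7 then undergoes 6-exo Friedel–Crafts hydroxyalkylation on its own phloroglucinol ring (ring C of the upper unit, 9), the 4-hydroxyl ionises to a benzylic cation stabilised by the 5,7-dibenzyloxy ring A, and C8 of the excess 8 attacks anti to the bulky 3-silyloxy group, which sets C4 as 4R (3,4-trans), before fluoride removes the silyl group (should 8 add to the aldehyde before 7 cyclises, ionisation and closure of ring A onto the same carbon give the same skeleton); the closest known reactions are Lewis-acid epoxy-arene cyclisations of aryl glycidyl ethers to chroman-3-ols and the Lewis-acid coupling of C4-oxygenated 2,3-cis-flavan-3-ols with flavan-3-ol nucleophiles, which is 4β- and C8-selective.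

Step 7
Reactants: 11 (2R,3R,4R)-5,7-bis(benzyloxy)-4-[(2R,3R)-5,7-bis(benzyloxy)-3-hydroxy-2-phenylchroman-8-yl]-2-phenylchroman-3-ol
Product: 12 (2R,3R,4R)-4-[(2R,3R)-3,5,7-trihydroxy-2-phenylchroman-8-yl]-2-phenylchroman-3,5,7-triol (target)
Conditions: H2 (1 atm), Pd(OH)2/C, THF/MeOH/H2O, rt
Reagents that add atoms: none
Why: Catalytic hydrogenolysis removes the four benzyl ethers; the C2–O1 bonds and the C4–C8' bond of benzylated flavan-3-ol dimers are expected to survive these mild conditions, so no stereocentre is touched.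

**Compound list**

1 | (±)-1-phenylprop-2-en-1-ol (racemic) | C=CC(O)c1ccccc1 | starting material
2 | (1S,2R)-2,3-epoxy-1-phenylpropan-1-ol | O[C@@H](c1ccccc1)[C@H]1CO1 | intermediate
3 | 3,5-bis(benzyloxy)phenol | Oc1cc(OCc2ccccc2)cc(OCc2ccccc2)c1 | starting material
4 | (2R)-2-[(R)-[3,5-bis(benzyloxy)phenoxy](phenyl)methyl]oxirane | c1ccccc1COc1cc(OCc2ccccc2)cc(O[C@H](c2ccccc2)[C@H]2CO2)c1 | intermediate
5 | (2R,3R)-3-[3,5-bis(benzyloxy)phenoxy]-3-phenylpropane-1,2-diol | c1ccccc1COc1cc(OCc2ccccc2)cc(O[C@H](c2ccccc2)[C@H](O)CO)c1 | intermediate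
6 | (2R,3R)-3-[3,5-bis(benzyloxy)phenoxy]-3-phenyl-1,2-bis(triethylsilyloxy)propane | c1ccccc1COc1cc(OCc2ccccc2)cc(O[C@H](c2ccccc2)[C@H](O[Si](CC)(CC)CC)CO[Si](CC)(CC)CC)c1 | intermediate
7 | (2S,3R)-3-[3,5-bis(benzyloxy)phenoxy]-3-phenyl-2-(triethylsilyloxy)propanal | c1ccccc1COc1cc(OCc2ccccc2)cc(O[C@H](c2ccccc2)[C@H](O[Si](CC)(CC)CC)C=O)c1 | intermediate
8 | (2R,3R)-5,7-bis(benzyloxy)-2-phenylchroman-3-ol | O[C@@H]1Cc2c(OCc3ccccc3)cc(OCc3ccccc3)cc2O[C@@H]1c1ccccc1 | intermediate (not isolated)
9 | (2R,3R)-5,7-bis(benzyloxy)-2-phenyl-3-(triethylsilyloxy)chroman-4-ol (both C4 epimers; C4 left undefined) | C(Oc1cc(OCc2ccccc2)c2c(c1)O[C@H](c1ccccc1)[C@H](O[Si](CC)(CC)CC)C2O)c1ccccc1 | intermediate (not isolated)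
10 | (2R,3R,4R)-5,7-bis(benzyloxy)-4-[(2R,3R)-5,7-bis(benzyloxy)-3-hydroxy-2-phenylchroman-8-yl]-2-phenyl-3-(triethylsilyloxy)chromane | C(Oc1cc(OCc2ccccc2)c2c(c1)O[C@H](c1ccccc1)[C@H](O[Si](CC)(CC)CC)[C@H]2c1c(OCc2ccccc2)cc(OCc2ccccc2)c2c1O[C@H](c1ccccc1)[C@H](O)C2)c1ccccc1 | intermediate (not isolated)
11 | (2R,3R,4R)-5,7-bis(benzyloxy)-4-[(2R,3R)-5,7-bis(benzyloxy)-3-hydroxy-2-phenylchroman-8-yl]-2-phenylchroman-3-ol | C(Oc1cc(OCc2ccccc2)c2c(c1)O[C@H](c1ccccc1)[C@H](O)[C@H]2c1c(OCc2ccccc2)cc(OCc2ccccc2)c2c1O[C@H](c1ccccc1)[C@H](O)C2)c1ccccc1 | intermediate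
12 | (2R,3R,4R)-4-[(2R,3R)-3,5,7-trihydroxy-2-phenylchroman-8-yl]-2-phenylchroman-3,5,7-triol | Oc1cc(O)c2c(c1)O[C@H](c1ccccc1)[C@H](O)[C@H]2c1c(O)cc(O)c2c1O[C@H](c1ccccc1)[C@H](O)C2 | target

**Step count and risks**

Total steps: 7. Longest linear sequence: 7 (1 → 2 → 4 → 5 → 6 → 7 → 11 → 12); compound 4 also enters step 6 directly as the second partner.

Steps most likely to fail:

Step 6 (cascade). The risks are self-condensation of 7 through its own electron-rich ring, some C6 attack giving the 4→6 isomer, and 5-exo instead of 6-endo epoxide opening. The fallback sets out from 4: close ring C alone (BF3·OEt2 cat., CH2Cl2, −78 °C) and isolate 8. Oxidise part of 8 at C4 with DDQ in CH2Cl2 containing 2-ethoxyethanol to the 4β ether (2R,3R,4S)-5,7-bis(benzyloxy)-4-(2-ethoxyethoxy)-2-phenylchroman-3-ol F1. Couple F1 with 8 (4 equiv) under TMSOTf (cat.) in CH2Cl2 at −78 °C, which comes back to the route at 11. In this variant the C4 electrophile comes from benzylic C–H oxidation of a closed flavan instead of an acyclic aldehyde, the two rings C are closed in separate operations, and steps 3 to 5 are no longer needed.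

Step 5 (selective Swern oxidation). The risks are attack of the chlorosulfonium reagent on the electron-rich ring and amine-induced loss of the β-aryloxide from 7. The fallback sets out from 4: one-carbon homologation of the epoxide with dimethylsulfonium methylide (Me3S+ I−, n-BuLi, THF, −10 °C → rt) gives the allylic alcohol (1R,2R)-1-[3,5-bis(benzyloxy)phenoxy]-1-phenylbut-3-en-2-ol F2. Silylation (Et3SiCl, imidazole, DMF) gives triethyl{[(1R,2R)-1-[3,5-bis(benzyloxy)phenoxy]-1-phenylbut-3-en-2-yl]oxy}silane F3. Oxidative cleavage of the vinyl group (OsO4 cat., NaIO4, 2,6-lutidine, dioxane/H2O) comes back to the route at 7. The aldehyde is then made by alkene cleavage under near-neutral conditions, with no activated sulfoxide and no amine base.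

Step 2 (Mitsunobu etherification). The risks are sluggish displacement at the hindered benzylic carbinol or alkylation of the hydrazide. The fallback sets out from 2: convert it at −20 °C (MsCl, Et3N, CH2Cl2) into the sulfonate (S)-[(2R)-oxiran-2-yl](phenyl)methyl methanesulfonate F4. Displace this with the caesium phenoxide of 3 (Cs2CO3, DMF, 0 °C → rt), which comes back to the route at 4. This is a Williamson-type SN2 on an isolated sulfonate with the same inversion; at this temperature phenoxide attack on the terminal epoxide is slow compared with benzylic displacement.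

**Further compounds**

F1 | step 6 | (2R,3R,4S)-5,7-bis(benzyloxy)-4-(2-ethoxyethoxy)-2-phenylchroman-3-ol | C(Oc1cc(OCc2ccccc2)c2c(c1)O[C@H](c1ccccc1)[C@H](O)[C@H]2OCCOCC)c1ccccc1
F2 | step 5 | (1R,2R)-1-[3,5-bis(benzyloxy)phenoxy]-1-phenylbut-3-en-2-ol | c1ccccc1COc1cc(OCc2ccccc2)cc(O[C@H](c2ccccc2)[C@H](O)C=C)c1
F3 | step 5 | triethyl{[(1R,2R)-1-[3,5-bis(benzyloxy)phenoxy]-1-phenylbut-3-en-2-yl]oxy}silane | c1ccccc1COc1cc(OCc2ccccc2)cc(O[C@H](c2ccccc2)[C@H](O[Si](CC)(CC)CC)C=C)c1
F4 | step 2 | (S)-[(2R)-oxiran-2-yl](phenyl)methyl methanesulfonate | CS(=O)(=O)O[C@@H](c1ccccc1)[C@H]1CO1
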